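Numbering used below: C1 lactone carbonyl, C2 CH(CH3), C3 ketone, C4 C(OH)(CH2OH), C5 CH2, C6(CH3)=C7, C8 CH(CH3), C9 CH2, C10 C(=CH2), C11=C12(CH2OH), C13 CH(Et)O. The target is (2R,4R,6E,8S,11E,13S).

Assumption: C2 lies between two carbonyls and is enolisable, so 2R is taken to be the thermodynamic epimer in the ring; the facial sense of the ligand-controlled step 3 is as written, and the mirror-image ligand is used if a model run shows the opposite sense; the phosphine enantiomer for step 7 is assigned by a model run.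

**Retrosynthetic overview**
1. Target ⇐ deprotection and C2 equilibration ⇐ protected macrolide 19 ⇐ acylketene macrolactonisation (C1–O), the only ring-forming step; the dioxolane ring is carried in with 8.
2. Seco ester 17 ⇐ nickel-catalysed reductive enyne–propanal coupling (C12–C13, 11E diene, C13 carbinol) and crossed Claisen condensation (C2–C3) of acid 12.
3. Acid 12 ⇐ Ireland–Claisen rearrangement (C4–C5, 6E alkene, C7→C4 chirality transfer) of the glycerate ester of carbinol 7 ⇐ aldehyde 5 + 2-bromopropene.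
4. Key step: aldehyde 5 ⇐ enantioselective radical (SOMO) α-allylation of propanal with 2-alkynyl allylsilane 3, which forms C8–C9, sets C8 and unveils the C10 methylidene at once.
5. All 21 carbons come from seven three-carbon pieces.

**Route**

Step 1
Reactants: 1 (2-bromoprop-2-en-1-yl)trimethylsilane; 2 tert-butyldimethyl(prop-2-yn-1-yloxy)silane
Product: 3 tert-butyldimethyl{[4-(trimethylsilylmethyl)pent-4-en-2-yn-1-yl]oxy}silane
Conditions: Pd(PPh3)2Cl2 (3 mol %), CuI (5 mol %), Et3N, THF, 25→45 °C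
Reagents that add atoms: none
Why: Sonogashira coupling, in which zerovalent palladium inserts into the vinylic C–Br bond of 1 and the copper acetylide of 2 transmetalates, while the allylsilane and silyl ether are inert to the amine base and no stereocentre is formed.

Step 2
Reactants: 3 tert-butyldimethyl{[4-(trimethylsilylmethyl)pent-4-en-2-yn-1-yl]oxy}silane; 4 propanal
Product: 5 (2S)-7-[(tert-butyldimethylsilyl)oxy]-2-methyl-4-methylidenehept-5-ynal
Conditions: 3 (2 equiv, excess recovered), (2R,5R)-5-benzyl-2-tert-butyl-3-methylimidazolidin-4-one·CF3CO2H (20 mol %), (NH4)2Ce(NO3)6 (2.5 equiv), NaHCO3 (2 equiv), H2O (2 equiv), DME, −20 °C, 24 h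
Reagents that add atoms: none
Why: Organocatalytic SOMO-activation α-allylation (radical addition then radical–polar crossover), in which tetravalent cerium oxidises the catalyst-bound enamine of 4 to a 3π-electron radical cation that adds to the CH2= terminus of 3 (2-aryl, 2-ester and 2-alkyl allylsilanes are precedented, the 2-alkynyl case is an extension), a second oxidation and loss of silicon give the C10 methylidene, and the benzyl group of the (2R,5R) catalyst blocks the Si face so the C8–C9 bond forms on the Re face to give 8S.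

Step 3
Reactants: 5 (2S)-7-[(tert-butyldimethylsilyl)oxy]-2-methyl-4-methylidenehept-5-ynal; 6 2-bromopropene
Product: 7 (3S,4S)-9-[(tert-butyldimethylsilyl)oxy]-2,4-dimethyl-6-methylidenenon-1-en-7-yn-3-ol
Conditions: 6 (3 equiv), CrCl2 (4 equiv), (R)-N-[2-(4-tert-butyl-4,5-dihydro-1,3-oxazol-2-yl)-6-methylphenyl]methanesulfonamide (4.4 equiv, recovered), Et3N (4.4 equiv), NiCl2 (10 mol %), THF, 25 °C
Reagents that add atoms: none
Why: Ligand-controlled Nozaki–Hiyama–Kishi coupling, in which nickel activates the C–Br bond of 6, the isopropenyl group passes to chromium held by the chiral sulfonamide, and addition to the Re face of the aldehyde overrides the weak Felkin bias to give the 7S relay carbinol (C7 anti to C8).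

Step 4
Reactants: 7 (3S,4S)-9-[(tert-butyldimethylsilyl)oxy]-2,4-dimethyl-6-methylidenenon-1-en-7-yn-3-ol; 8 2,2-dimethyl-1,3-dioxolane-4-carboxylic acid (racemic)
Product: 9 (3S,4S)-9-[(tert-butyldimethylsilyl)oxy]-2,4-dimethyl-6-methylidenenon-1-en-7-yn-3-yl 2,2-dimethyl-1,3-dioxolane-4-carboxylate (both epimers at the dioxolane carbon)
Conditions: 8 (1.5 equiv), DCC (1.6 equiv), DMAP (0.2 equiv), CH2Cl2, 0→25 °C
Reagents that add atoms: none
Why: Steglich esterification of the hindered secondary allylic alcohol, where the dioxolane stereocentre may be racemic because it is planarised in the next step.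

Step 5
Reactants: 9 (3S,4S)-9-[(tert-butyldimethylsilyl)oxy]-2,4-dimethyl-6-methylidenenon-1-en-7-yn-3-yl 2,2-dimethyl-1,3-dioxolane-4-carboxylate
Product: 12 (4R)-4-[(2E,4S)-9-[(tert-butyldimethylsilyl)oxy]-2,4-dimethyl-6-methylidenenon-2-en-7-yn-1-yl]-2,2-dimethyl-1,3-dioxolane-4-carboxylic acid, via silyl ketene acetal 10 (not isolated), via trimethylsilyl ester 11 (not isolated)
Conditions: LiN(iPr)2 (1.3 equiv), Me3SiCl/Et3N (premixed, internal quench), THF, −100→25 °C, 4 h; pH 5 citrate work-up
Reagents that add atoms: none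
Why: Ireland–Claisen [3,3]-sigmatropic rearrangement, in which lithium chelation puts the enolate oxygen cis to the ring oxygen, internal silylation outruns β-elimination, and a chair transition state with the C8 branch equatorial forms C4–C5 and the 6E alkene while transferring 7S to the 4R quaternary centre.

Step 6
Reactants: 12 (4R)-4-[(2E,4S)-9-[(tert-butyldimethylsilyl)oxy]-2,4-dimethyl-6-methylidenenon-2-en-7-yn-1-yl]-2,2-dimethyl-1,3-dioxolane-4-carboxylic acid; 13 tert-butyl propanoate
Product: 16 tert-butyl (2RS)-3-{(4R)-4-[(2E,4S)-9-[(tert-butyldimethylsilyl)oxy]-2,4-dimethyl-6-methylidenenon-2-en-7-yn-1-yl]-2,2-dimethyl-1,3-dioxolan-4-yl}-2-methyl-3-oxopropanoate, via acyl imidazole 14 (not isolated), via lithium enolate 15 (not isolated)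
Conditions: 1,1'-carbonyldiimidazole (1.2 equiv), THF, 40 °C; added to 13 (3 equiv)/LiN(iPr)2 (3 equiv), THF, −78→−20 °C; AcOH quench
Reagents that add atoms: none
Why: Crossed Claisen condensation, in which the non-enolisable acyl imidazole is C-acylated by the ester enolate and a further equivalent of enolate deprotonates the product, giving the β-keto ester as a C2 epimer mixture that is corrected at the end.

Step 7
Reactants: 16 tert-butyl (2RS)-3-{(4R)-4-[(2E,4S)-9-[(tert-butyldimethylsilyl)oxy]-2,4-dimethyl-6-methylidenenon-2-en-7-yn-1-yl]-2,2-dimethyl-1,3-dioxolan-4-yl}-2-methyl-3-oxopropanoate; 4 propanal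
Product: 17 tert-butyl (2RS)-3-{(4R)-4-[(2E,4S,7E,9S)-8-{[(tert-butyldimethylsilyl)oxy]methyl}-9-hydroxy-2,4-dimethyl-6-methylideneundeca-2,7-dien-1-yl]-2,2-dimethyl-1,3-dioxolan-4-yl}-2-methyl-3-oxopropanoate
Conditions: 4 (3 equiv), Ni(cod)2 [bis(1,5-cyclooctadiene)nickel] (10 mol %), neomenthyldiphenylphosphine (20 mol %, whichever enantiomer gives the 13S carbinol), Et3B (2.5 equiv), EtOAc/1,3-dimethylimidazolidin-2-one 1:1, 25 °C
Reagents that add atoms: none
Why: Nickel-catalysed reductive coupling of a 1,3-enyne with an aldehyde (Jamison type), in which oxidative cyclisation forms C12–C13 at the alkyne carbon distal to the directing alkene, ethyl transfer from boron and β-hydride elimination deliver H to C11 by syn addition (11E, C10 cis to CH2O), and the chiral phosphine favours the 13S carbinol with only moderate selectivity expected, so the minor 13-epimer is removed by chromatography.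

Step 8
Reactants: 17 tert-butyl (2RS)-3-{(4R)-4-[(2E,4S,7E,9S)-8-{[(tert-butyldimethylsilyl)oxy]methyl}-9-hydroxy-2,4-dimethyl-6-methylideneundeca-2,7-dien-1-yl]-2,2-dimethyl-1,3-dioxolan-4-yl}-2-methyl-3-oxopropanoate
Product: 19 protected macrolide (target carrying the C4-OH/C4-CH2OH pair as isopropylidene acetal and the C12-CH2OH as TBS ether; C2 epimer mixture), via acylketene 18 (not isolated)
Conditions: toluene, 110 °C, 0.5 mM, syringe-pump addition over 10 h
Reagents that add atoms: none
Why: Acylketene macrolactonisation, in which thermal loss of tert-butanol from the β-keto tert-butyl ester gives the acylketene that is trapped at high dilution by the only free hydroxyl (C13) to close the 14-membered lactone without touching any centre other than the labile C2.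

Step 9
Reactants: 19 protected macrolide
Product: 20 (3R,5R,7E,9S,12E,14S)-14-ethyl-5-hydroxy-5,13-bis(hydroxymethyl)-3,7,9-trimethyl-11-methylideneoxacyclotetradeca-7,12-diene-2,4-dione (target; 2R,4R,8S,13S in the numbering above)
Conditions: AcOH/THF/H2O 3:1:1, 40 °C
Reagents that add atoms: none
Why: Mild acid hydrolysis of the isopropylidene acetal and the primary silyl ether, during which C2 equilibrates through the enol to the more stable 2R epimer (thermodynamic control).

**Compound list**
1 | (2-bromoprop-2-en-1-yl)trimethylsilane | C=C(Br)C[Si](C)(C)C | starting material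
2 | tert-butyldimethyl(prop-2-yn-1-yloxy)silane (prop-2-yn-1-ol carried as its TBS ether) | C#CCO[Si](C)(C)C(C)(C)C | starting material
3 | tert-butyldimethyl{[4-(trimethylsilylmethyl)pent-4-en-2-yn-1-yl]oxy}silane | C=C(C[Si](C)(C)C)C#CCO[Si](C)(C)C(C)(C)C | intermediate
4 | propanal | CCC=O | starting material
5 | (2S)-7-[(tert-butyldimethylsilyl)oxy]-2-methyl-4-methylidenehept-5-ynal | O=C[C@@H](C)CC(=C)C#CCO[Si](C)(C)C(C)(C)C | intermediate
6 | 2-bromopropene | C=C(C)Br | starting material
7 | (3S,4S)-9-[(tert-butyldimethylsilyl)oxy]-2,4-dimethyl-6-methylidenenon-1-en-7-yn-3-ol | C=C(C)[C@@H](O)[C@@H](C)CC(=C)C#CCO[Si](C)(C)C(C)(C)C | intermediate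
8 | 2,2-dimethyl-1,3-dioxolane-4-carboxylic acid, racemic (glyceric acid carried as its acetonide) | CC1(C)OCC(C(=O)O)O1 | starting material
9 | glycerate acetonide ester of 7 (both epimers at the dioxolane carbon) | C=C(C)[C@@H](OC(=O)C1COC(C)(C)O1)[C@@H](C)CC(=C)C#CCO[Si](C)(C)C(C)(C)C | intermediate
10 | O-trimethylsilyl ketene acetal of 9 (OSiMe3 cis to the ring oxygen) | C=C(C)[C@@H](O/C(O[Si](C)(C)C)=C1/OC(C)(C)OC1)[C@@H](C)CC(=C)C#CCO[Si](C)(C)C(C)(C)C | intermediate (not isolated)
11 | trimethylsilyl ester of 12 | C[Si](C)(C)OC(=O)[C@@]1(C/C(C)=C/[C@@H](C)CC(=C)C#CCO[Si](C)(C)C(C)(C)C)COC(C)(C)O1 | intermediate (not isolated)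
12 | (4R)-4-[(2E,4S)-9-[(tert-butyldimethylsilyl)oxy]-2,4-dimethyl-6-methylidenenon-2-en-7-yn-1-yl]-2,2-dimethyl-1,3-dioxolane-4-carboxylic acid | OC(=O)[C@@]1(C/C(C)=C/[C@@H](C)CC(=C)C#CCO[Si](C)(C)C(C)(C)C)COC(C)(C)O1 | intermediate
13 | tert-butyl propanoate (propanoic acid carried as its tert-butyl ester) | CCC(=O)OC(C)(C)C | starting material
14 | N-acylimidazole of 12 | O=C(n1ccnc1)[C@@]1(C/C(C)=C/[C@@H](C)CC(=C)C#CCO[Si](C)(C)C(C)(C)C)COC(C)(C)O1 | intermediate (not isolated)
15 | lithium enolate of 13 | [Li+].CC=C([O-])OC(C)(C)C | intermediate (not isolated)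
16 | tert-butyl (2RS)-3-{(4R)-4-[(2E,4S)-9-[(tert-butyldimethylsilyl)oxy]-2,4-dimethyl-6-methylidenenon-2-en-7-yn-1-yl]-2,2-dimethyl-1,3-dioxolan-4-yl}-2-methyl-3-oxopropanoate | CC(C(=O)OC(C)(C)C)C(=O)[C@@]1(C/C(C)=C/[C@@H](C)CC(=C)C#CCO[Si](C)(C)C(C)(C)C)COC(C)(C)O1 | intermediate
17 | tert-butyl (2RS)-3-{(4R)-4-[(2E,4S,7E,9S)-8-{[(tert-butyldimethylsilyl)oxy]methyl}-9-hydroxy-2,4-dimethyl-6-methylideneundeca-2,7-dien-1-yl]-2,2-dimethyl-1,3-dioxolan-4-yl}-2-methyl-3-oxopropanoate | CC(C(=O)OC(C)(C)C)C(=O)[C@@]1(C/C(C)=C/[C@@H](C)CC(=C)/C=C(\CO[Si](C)(C)C(C)(C)C)[C@@H](O)CC)COC(C)(C)O1 | intermediate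
18 | acylketene from 17 | O=C=C(C)C(=O)[C@@]1(C/C(C)=C/[C@@H](C)CC(=C)/C=C(\CO[Si](C)(C)C(C)(C)C)[C@@H](O)CC)COC(C)(C)O1 | intermediate (not isolated)
19 | protected macrolide (C4 diol as acetonide, C12-CH2OH as TBS ether, C2 epimers) | C=C1/C=C(\CO[Si](C)(C)C(C)(C)C)[C@H](CC)OC(=O)C(C)C(=O)[C@]2(COC(C)(C)O2)C/C(C)=C/[C@@H](C)C1 | intermediate
20 | (3R,5R,7E,9S,12E,14S)-14-ethyl-5-hydroxy-5,13-bis(hydroxymethyl)-3,7,9-trimethyl-11-methylideneoxacyclotetradeca-7,12-diene-2,4-dione | C=C1/C=C(\CO)[C@H](CC)OC(=O)[C@H](C)C(=O)[C@](O)(CO)C/C(C)=C/[C@@H](C)C1 | target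

**Step count and risk**

Total steps: 9. Longest linear sequence: 9 (1/2 → 20); every building block is commercial.

The three steps most likely to fail are 2, 5 and 7.

Step 2 (radical α-allylation). The 2-alkynyl allylsilane is an untested acceptor, and the propargylic radical or cation may be diverted or the ee may be low. The fallback sets out from 2 and rejoins at 5, replacing the radical step with an auxiliary-controlled enolate alkylation. The sodium enolate (NaN(SiMe3)2, THF, −78 °C) of commercial (R)-4-benzyl-3-propanoyl-1,3-oxazolidin-2-one is alkylated with 2,3-dibromopropene on the face away from the benzyl group, giving (R)-4-benzyl-3-[(2S)-4-bromo-2-methylpent-4-enoyl]-1,3-oxazolidin-2-one F1. Sonogashira coupling of its vinyl bromide with 2 (conditions of step 1) gives (R)-4-benzyl-3-[(2S)-7-[(tert-butyldimethylsilyl)oxy]-2-methyl-4-methylidenehept-5-ynoyl]-1,3-oxazolidin-2-one F2. LiBH4 (THF/MeOH, 0 °C) removes the auxiliary to give (2S)-7-[(tert-butyldimethylsilyl)oxy]-2-methyl-4-methylidenehept-5-yn-1-ol F3, and Dess–Martin oxidation returns 5.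

Step 5 (Ireland–Claisen). The chirality transfer depends on one ketene acetal geometry, and the glycerate enolate can β-eliminate.

Step 7 (reductive coupling). Enantiocontrol with enynes is only moderate, and the β-keto ester may interfere. The fallback sets out from 16 and rejoins at 17, setting C13 by oxidation and reagent-controlled reduction instead of in the C–C bond formation. The coupling is run with achiral PBu3, giving 17 together with the 13-epimer of 17 F4. MnO2 (CH2Cl2) oxidises only the dienylic alcohol of the mixture to tert-butyl (2RS)-3-{(4R)-4-[(2E,4S,7E)-8-{[(tert-butyldimethylsilyl)oxy]methyl}-2,4-dimethyl-6-methylidene-9-oxoundeca-2,7-dien-1-yl]-2,2-dimethyl-1,3-dioxolan-4-yl}-2-methyl-3-oxopropanoate F5. (R)-2-Methyl-CBS-oxazaborolidine with catecholborane (toluene, −78 °C) reduces the unhindered dienyl ethyl ketone, with the dienyl group as the large substituent, to 13S-configured 17; the hindered and largely enolised C3 ketone is left alone.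

**Further compounds**
F1 | step 2 | (R)-4-benzyl-3-[(2S)-4-bromo-2-methylpent-4-enoyl]-1,3-oxazolidin-2-one | C=C(Br)C[C@H](C)C(=O)N1[C@H](Cc2ccccc2)COC1=O
F2 | step 2 | (R)-4-benzyl-3-[(2S)-7-[(tert-butyldimethylsilyl)oxy]-2-methyl-4-methylidenehept-5-ynoyl]-1,3-oxazolidin-2-one | C=C(C#CCO[Si](C)(C)C(C)(C)C)C[C@H](C)C(=O)N1[C@H](Cc2ccccc2)COC1=O
F3 | step 2 | (2S)-7-[(tert-butyldimethylsilyl)oxy]-2-methyl-4-methylidenehept-5-yn-1-ol | C=C(C#CCO[Si](C)(C)C(C)(C)C)C[C@H](C)CO
F4 | step 7 | 13-epimer of 17 (9R in the side chain) | CC(C(=O)OC(C)(C)C)C(=O)[C@@]1(C/C(C)=C/[C@@H](C)CC(=C)/C=C(\CO[Si](C)(C)C(C)(C)C)[C@H](O)CC)COC(C)(C)O1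
F5 | step 7 | tert-butyl (2RS)-3-{(4R)-4-[(2E,4S,7E)-8-{[(tert-butyldimethylsilyl)oxy]methyl}-2,4-dimethyl-6-methylidene-9-oxoundeca-2,7-dien-1-yl]-2,2-dimethyl-1,3-dioxolan-4-yl}-2-methyl-3-oxopropanoate | CC(C(=O)OC(C)(C)C)C(=O)[C@@]1(C/C(C)=C/[C@@H](C)CC(=C)/C=C(\CO[Si](C)(C)C(C)(C)C)C(=O)CC)COC(C)(C)O1
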